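**Strategy**

The cyclohexane is read as an α-terpineol unit: its CH–CH3 carbon (C8) lies para to the CH that carries C(CH3)2OH (C5). The bond from C5 to the neighbouring ring CH2 (C6) is therefore made by a linalyl-to-terpinyl cation–olefin cyclisation, which in one operation closes the six-membered ring, sets C5 and installs the carbinol oxygen. The precursor is a 2,3-disubstituted cyclopentanone bearing a tertiary vinyl carbinol next to a quaternary carbon with a 2-methylpropenyl group. The cyclopentanone is a temporary ring: a later Grob fragmentation releases the propanoic acid chain and an exocyclic alkene, whose epoxide is annulated to the tropone.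

Key step: step 3

Remark on locants (terpenoid-type, used throughout): C1–C3 = propanoic acid chain (C3 = CO2H); C4 = carbinol carbon; C5 = ring CH bearing C4; C6, C7 = ring CH2; C8 = ring CH(CH3); C9 = spiro carbon; C10 = quaternary ring carbon; C11 = dihydrofuran CH2.

**Route**

Step 1
Reactants: 1 3-methylcyclopent-2-en-1-one; 2 1-bromo-2-methylprop-1-ene
Product: 6 (R)-trimethyl{[3-methyl-3-(2-methylprop-1-en-1-yl)cyclopent-1-en-1-yl]oxy}silane, via alkenyllithium 3 (not isolated), via alkenylalane 4 (not isolated), via aluminium enolate 5 (not isolated)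
Conditions: 2, t-BuLi (2 equiv), Et2O, −78 °C; Me2AlCl; then 1, Cu(OTf)2 (5 mol %), N,N-bis(1-phenylethyl)-P,P-diphenylphosphinous amide (10 mol %, the enantiomer that delivers (R)-6), Et2O, −30 °C; then Me3SiOTf, −30 → 0 °C
Reagents that add atoms: trimethylsilyl trifluoromethanesulfonate, C[Si](C)(C)OS(=O)(=O)C(F)(F)F
Why: Copper-catalysed asymmetric conjugate addition of the alkenylalane to the β-methyl enone should build the quaternary carbon C10 with the absolute configuration fixed by the chiral ligand, and O-silylation of the aluminium enolate stores the regiodefined C3=C9 enolate.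

Step 2
Reactants: 6 (R)-silyl enol ether; 7 but-3-en-2-one
Product: 9 (3R)-2-(2-hydroxybut-3-en-2-yl)-3-methyl-3-(2-methylprop-1-en-1-yl)cyclopentan-1-one (diastereomer mixture at C2 and at the carbinol carbon), via lithium enolate 8 (not isolated)
Conditions: MeLi, THF, 0 °C; then 7, −78 °C, 10 min; AcOH, −78 °C
Reagents that add atoms: none
Why: Silicon–lithium exchange regenerates the regiodefined enolate, which should add 1,2 to the enone carbonyl under kinetic control (aldol addition) to give the tertiary vinyl carbinol; both new stereocentres are destroyed in step 3.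

Step 3
Reactants: 9 aldol adduct
Product: 11 (3aR,4S)-4-(2-hydroxypropan-2-yl)-3a,7-dimethyl-2,3,3a,4,5,6-hexahydro-1H-inden-1-one, via cyclised formate 10 (not isolated)
Conditions: HCO2H (98 %), 20 °C; evaporate; then K2CO3, MeOH, 20 °C
Reagents that add atoms: formic acid, OC=O
Why: Ionisation of the tertiary allylic alcohol in formic acid should give a linalyl-type allyl cation whose cisoid form is attacked at its primary terminus C6 by C5 of the 2-methylpropenyl group, and the tertiary cation at C4 is captured by formate; K2CO3 in methanol then cleaves the formate and moves the ring double bond into conjugation with the ketone. The closest known reaction type is the acid-mediated cyclisation of linalool or nerolidol to α-terpineol or bisabolol. The six-membered ring closes in the 6-exo-trig mode with respect to the attacking alkene, while the allyl unit becomes endocyclic. The new stereocentre C5 is controlled by the quaternary centre C10: in the chair-like transition state the angular methyl is axial, the cyclopentanone CH2 is equatorial and the developing C(CH3)2 cation takes the equatorial position, cis to the angular methyl. The step needs attack by the alkene rather than by the ketone oxygen, and capture rather than elimination of the C4 cation; the gem-disubstituted tether, the nucleophilic trisubstituted alkene and the nucleophilic solvent in large excess are expected to secure this. The epimerisable centre C9 lets both diastereomers of 9 converge.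

Step 4
Reactants: 11 enone alcohol
Product: 12 (3aR,4S)-3a,7-dimethyl-4-[2-(triethylsilyloxy)propan-2-yl]-2,3,3a,4,5,6-hexahydro-1H-inden-1-one
Conditions: Et3SiOTf, 2,6-lutidine, CH2Cl2, −78 → 0 °C
Reagents that add atoms: triethylsilyl trifluoromethanesulfonate, CC[Si](CC)(CC)OS(=O)(=O)C(F)(F)F
Why: Silylation of the tertiary alcohol is a standard protection and should prevent this hydroxyl from opening the epoxide made in step 8.

Step 5
Reactants: 12 silyl-protected enone
Product: 13 triethyl({(3aR,4S,7R)-3a,7-dimethyl-4-[2-(triethylsilyloxy)propan-2-yl]-3,3a,4,5,6,7-hexahydro-2H-inden-1-yl}oxy)silane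
Conditions: Et3SiH, RhCl(PPh3)3 (2 mol %), PhMe, 60 °C
Reagents that add atoms: triethylsilane, CC[SiH](CC)CC
Why: Rhodium-catalysed 1,4-hydrosilylation of the s-cis enone should deliver hydride to C8 from the face opposite to the angular methyl, which places the C8 methyl cis to the angular methyl, and gives the regiodefined silyl enol ether.

Step 6
Reactants: 13 silyl enol ether
Product: 14 (3aR,4S,7R,7aR)-7a-[(dimethylamino)methyl]-3a,7-dimethyl-4-[2-(triethylsilyloxy)propan-2-yl]octahydro-1H-inden-1-one (configuration at C7a is of no consequence)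
Conditions: CH2=NMe2+ I−, CH2Cl2, 20 °C; aq. NaHCO3
Reagents that add atoms: dimethyl(methylidene)ammonium iodide, C=[N+](C)C.[I-]
Why: A Mukaiyama–Mannich reaction of the silyl enol ether with the small iminium ion should place the one-carbon unit C11 on C9 regiospecifically.

Step 7
Reactants: 14 Mannich base
Product: 16 3-{(1R,3R,6S)-1,3-dimethyl-2-methylidene-6-[2-(triethylsilyloxy)propan-2-yl]cyclohexyl}propanoic acid, via ammonium iodide 15 (not isolated)
Conditions: MeI, MeCN, 20 °C; then KOH, H2O/THF, 40 °C; aq. HCl (1 M), 0 °C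
Reagents that add atoms: potassium hydroxide, [K+].[OH-]
Why: Hydroxide adds to the ketone and the adduct should undergo Grob fragmentation (C3–C9 cleavage, loss of trimethylamine), since the quaternary C9 excludes elimination to an enone; this opens the temporary ring to the propanoic acid chain and the C9=C11 alkene.

Step 8
Reactants: 16 alkenoic acid
Product: 17 3-{(3S,4R,5S,8R)-4,8-dimethyl-5-[2-(triethylsilyloxy)propan-2-yl]-1-oxaspiro[2.5]octan-4-yl}propanoic acid
Conditions: DMDO, acetone, 0 °C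
Reagents that add atoms: dimethyldioxirane, CC1(C)OO1
Why: Dioxirane epoxidation should occur on the face of the exocyclic alkene opposite to the two flanking methyl groups (on C8 and C10), which sets C9 with its oxygen trans to both, as in the target.

Step 9
Reactants: 18 3-methylpentane-2,4-dione; 19 dimethyl carbonate
Product: 21 methyl 4-methyl-3,5-dioxohexanoate, via diketone dianion 20 (not isolated)
Conditions: LiN(i-Pr)2 (3 equiv), THF, −78 → 0 °C; then 19; aq. HCl
Reagents that add atoms: none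
Why: The 1,3-diketone dianion should be acylated at its terminal carbon by the carbonate (Claisen-type condensation) to give the β,δ-diketo ester.

Step 10
Reactants: 17 epoxy acid; 21 β,δ-diketo ester
Product: 24 3-{(2E,5S,6R,7S,10R)-2-(5-methoxy-3,5-dioxopentan-2-ylidene)-6,10-dimethyl-7-[2-(triethylsilyloxy)propan-2-yl]-1-oxaspiro[4.5]decan-6-yl}propanoic acid, via diketo ester trianion 22 (not isolated), via ring-opened hydroxy triketone 23 (not isolated)
Conditions: 21 (3 equiv), LiN(i-Pr)2 (9 equiv), THF, −78 → 0 °C; then 17, −78 → 20 °C; aq. NH4Cl; then PPTS, CH2Cl2, 20 °C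
Reagents that add atoms: none
Why: The terminal carbanion of the trianion should open the epoxide at its CH2 (SN2, C9 untouched), and the tertiary alkoxide then condenses with the adjacent ketone to the conjugated 2-alkylidenetetrahydrofuran (1,3-dicarbonyl polyanion–epoxide cyclisation).

Step 11
Reactants: 24 alkylidenetetrahydrofuran β-keto ester; 25 1,1-dimethoxypropan-2-one
Product: 26 3-{(2E,5S,6R,7S,10R)-2-[4-(methoxycarbonyl)-6,6-dimethoxy-5-methyl-3-oxohex-4-en-2-ylidene]-6,10-dimethyl-7-[2-(triethylsilyloxy)propan-2-yl]-1-oxaspiro[4.5]decan-6-yl}propanoic acid (alkene isomers at the new double bond)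
Conditions: 25 (excess), piperidine, AcOH, 4 Å MS, PhMe, 60 °C
Reagents that add atoms: none
Why: Knoevenagel condensation of the β-keto ester CH2 with the activated α,α-dialkoxy ketone should attach the last two ring carbons with the aldehyde carbon still masked, which fixes the regiochemistry of the tropone.

Step 12
Reactants: 26 Knoevenagel product
Product: 28 target acid, 3-[(2S,2'R,3'S,6'R)-3'-(2-hydroxypropan-2-yl)-6-(methoxycarbonyl)-2',5,6',8-tetramethyl-7-oxo-3,7-dihydrospiro[cyclohepta[b]furan-2,1'-cyclohexan]-2'-yl]propanoic acid, via enal 27 (not isolated)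
Conditions: TsOH·H2O, acetone/H2O (10:1), 50 °C
Reagents that add atoms: none
Why: Acid unmasks the aldehyde, the ring CH2 next to the enol ether carbon attacks it through the endocyclic enol ether tautomer (intramolecular vinylogous aldol condensation, seven-membered ring), and loss of water should give the aromatic tropone while the silyl ether is cleaved.

**Compound list**

1 | 3-methylcyclopent-2-en-1-one | CC1=CC(=O)CC1 | starting material
2 | 1-bromo-2-methylprop-1-ene | CC(C)=CBr | starting material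
3 | (2-methylprop-1-en-1-yl)lithium | [Li]C=C(C)C | intermediate
4 | dimethyl(2-methylprop-1-en-1-yl)aluminium | C[Al](C)C=C(C)C | intermediate
5 | dimethylaluminium (R)-3-methyl-3-(2-methylprop-1-en-1-yl)cyclopent-1-en-1-olate | CC(C)=C[C@@]1(C)CCC(O[Al](C)C)=C1 | intermediate
6 | (R)-trimethyl{[3-methyl-3-(2-methylprop-1-en-1-yl)cyclopent-1-en-1-yl]oxy}silane | CC(C)=C[C@@]1(C)CCC(O[Si](C)(C)C)=C1 | intermediate
7 | but-3-en-2-one | CC(=O)C=C | starting material
8 | lithium (R)-3-methyl-3-(2-methylprop-1-en-1-yl)cyclopent-1-en-1-olate | CC(C)=C[C@@]1(C)CCC(O[Li])=C1 | intermediate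
9 | (3R)-2-(2-hydroxybut-3-en-2-yl)-3-methyl-3-(2-methylprop-1-en-1-yl)cyclopentan-1-one, diastereomer mixture at C2 and carbinol carbon | CC(C)=C[C@@]1(C)CCC(=O)C1C(C)(O)C=C | intermediate
10 | 2-[(3aR,4S)-3a,7-dimethyl-1-oxo-2,3,3a,4,5,7a-hexahydro-1H-inden-4-yl]propan-2-yl formate, C7a epimers | CC1=CC[C@H](C(C)(C)OC=O)[C@@]2(C)CCC(=O)C12 | intermediate
11 | (3aR,4S)-4-(2-hydroxypropan-2-yl)-3a,7-dimethyl-2,3,3a,4,5,6-hexahydro-1H-inden-1-one | CC1=C2C(=O)CC[C@]2(C)[C@@H](C(C)(C)O)CC1 | intermediate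
12 | (3aR,4S)-3a,7-dimethyl-4-[2-(triethylsilyloxy)propan-2-yl]-2,3,3a,4,5,6-hexahydro-1H-inden-1-one | CC1=C2C(=O)CC[C@]2(C)[C@@H](C(C)(C)O[Si](CC)(CC)CC)CC1 | intermediate
13 | triethyl({(3aR,4S,7R)-3a,7-dimethyl-4-[2-(triethylsilyloxy)propan-2-yl]-3,3a,4,5,6,7-hexahydro-2H-inden-1-yl}oxy)silane | C[C@H]1C2=C(O[Si](CC)(CC)CC)CC[C@]2(C)[C@@H](C(C)(C)O[Si](CC)(CC)CC)CC1 | intermediate
14 | (3aR,4S,7R,7aR)-7a-[(dimethylamino)methyl]-3a,7-dimethyl-4-[2-(triethylsilyloxy)propan-2-yl]octahydro-1H-inden-1-one | C[C@H]1[C@@]2(CN(C)C)C(=O)CC[C@]2(C)[C@@H](C(C)(C)O[Si](CC)(CC)CC)CC1 | intermediate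
15 | ({(3aR,4S,7R,7aR)-3a,7-dimethyl-1-oxo-4-[2-(triethylsilyloxy)propan-2-yl]octahydro-1H-inden-7a-yl}methyl)trimethylammonium iodide | C[C@H]1[C@@]2(C[N+](C)(C)C)C(=O)CC[C@]2(C)[C@@H](C(C)(C)O[Si](CC)(CC)CC)CC1.[I-] | intermediate
16 | 3-{(1R,3R,6S)-1,3-dimethyl-2-methylidene-6-[2-(triethylsilyloxy)propan-2-yl]cyclohexyl}propanoic acid | C=C1[C@H](C)CC[C@H](C(C)(C)O[Si](CC)(CC)CC)[C@@]1(C)CCC(=O)O | intermediate
17 | 3-{(3S,4R,5S,8R)-4,8-dimethyl-5-[2-(triethylsilyloxy)propan-2-yl]-1-oxaspiro[2.5]octan-4-yl}propanoic acid | C1O[C@]12[C@H](C)CC[C@H](C(C)(C)O[Si](CC)(CC)CC)[C@@]2(C)CCC(=O)O | intermediate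
18 | 3-methylpentane-2,4-dione | CC(=O)C(C)C(C)=O | starting material
19 | dimethyl carbonate | COC(=O)OC | starting material
20 | dilithium 1,3-dianion of 3-methylpentane-2,4-dione | [Li+].[Li+].[CH2-]C(=O)[C-](C)C(C)=O | intermediate
21 | methyl 4-methyl-3,5-dioxohexanoate | COC(=O)CC(=O)C(C)C(C)=O | intermediate
22 | trilithium 2,4,6-trianion of methyl 4-methyl-3,5-dioxohexanoate | [Li+].[Li+].[Li+].[CH2-]C(=O)[C-](C)C(=O)[CH-]C(=O)OC | intermediate
23 | 3-{(1R,2S,3R,6S)-2-hydroxy-2-(7-methoxy-4-methyl-3,5,7-trioxoheptyl)-1,3-dimethyl-6-[2-(triethylsilyloxy)propan-2-yl]cyclohexyl}propanoic acid | COC(=O)CC(=O)C(C)C(=O)CC[C@]1(O)[C@H](C)CC[C@H](C(C)(C)O[Si](CC)(CC)CC)[C@@]1(C)CCC(=O)O | intermediate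
24 | 3-{(2E,5S,6R,7S,10R)-2-(5-methoxy-3,5-dioxopentan-2-ylidene)-6,10-dimethyl-7-[2-(triethylsilyloxy)propan-2-yl]-1-oxaspiro[4.5]decan-6-yl}propanoic acid | COC(=O)CC(=O)/C(C)=C1\CC[C@]2(O1)[C@H](C)CC[C@H](C(C)(C)O[Si](CC)(CC)CC)[C@@]2(C)CCC(=O)O | intermediate
25 | 1,1-dimethoxypropan-2-one | CC(=O)C(OC)OC | starting material
26 | 3-{(2E,5S,6R,7S,10R)-2-[4-(methoxycarbonyl)-6,6-dimethoxy-5-methyl-3-oxohex-4-en-2-ylidene]-6,10-dimethyl-7-[2-(triethylsilyloxy)propan-2-yl]-1-oxaspiro[4.5]decan-6-yl}propanoic acid | COC(=O)C(=C(C)C(OC)OC)C(=O)/C(C)=C1\CC[C@]2(O1)[C@H](C)CC[C@H](C(C)(C)O[Si](CC)(CC)CC)[C@@]2(C)CCC(=O)O | intermediate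
27 | 3-{(2E,5S,6R,7S,10R)-2-[4-(methoxycarbonyl)-5-methyl-3,6-dioxohex-4-en-2-ylidene]-6,10-dimethyl-7-[2-(triethylsilyloxy)propan-2-yl]-1-oxaspiro[4.5]decan-6-yl}propanoic acid | COC(=O)C(=C(C)C=O)C(=O)/C(C)=C1\CC[C@]2(O1)[C@H](C)CC[C@H](C(C)(C)O[Si](CC)(CC)CC)[C@@]2(C)CCC(=O)O | intermediate
28 | 3-[(2S,2'R,3'S,6'R)-3'-(2-hydroxypropan-2-yl)-6-(methoxycarbonyl)-2',5,6',8-tetramethyl-7-oxo-3,7-dihydrospiro[cyclohepta[b]furan-2,1'-cyclohexan]-2'-yl]propanoic acid (CNP0448476.4) | COC(=O)c1c(C)cc2c(c(C)c1=O)O[C@@]1(C2)[C@H](C)CC[C@H](C(C)(C)O)[C@@]1(C)CCC(=O)O | target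

**Summary**

Total step count: 12. Longest linear sequence: 11 steps (steps 1–8 and 10–12); step 9 prepares the diketo ester 21.

**Steps most likely to fail**

Step 3. The tertiary C4 cation may lose a proton instead of being captured, and facial selectivity may erode if ring closure runs through the cis-fused chair with the angular methyl equatorial. The fallback sets out from 9 and separates ring closure from hydration. Dehydration of 9 with methyl N-(triethylammoniosulfonyl)carbamate (Burgess reagent, PhH, 50 °C) gives the conjugated dienone, (3R,2E)-2-(but-3-en-2-ylidene)-3-methyl-3-(2-methylprop-1-en-1-yl)cyclopentan-1-one F1. A Me2AlCl-promoted intramolecular ene reaction (CH2Cl2, −78 → 0 °C) then closes the same C5–C6 bond, with a methyl hydrogen transferred to C7, and gives the isopropenyl enone, (3aR,4R)-3a,7-dimethyl-4-(prop-1-en-2-yl)-2,3,3a,4,5,6-hexahydro-1H-inden-1-one F2. Mukaiyama hydration of the 1,1-disubstituted alkene (Co(acac)2, PhSiH3, O2, i-PrOH) returns to the route at 11.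

Step 10. Substitution at the neopentyl-type epoxide CH2 may be slow, so that proton transfer to the polyanion and base-induced isomerisation of the epoxide to an allylic alcohol compete. The fallback sets out from 17 and splits the coupling in two. The small lithium enolate of ethyl acetate, with Et2AlCl in THF (−78 → 0 °C), opens the epoxide to the hydroxy ester, 3-{(1R,2S,3R,6S)-2-(3-ethoxy-3-oxopropyl)-2-hydroxy-1,3-dimethyl-6-[2-(triethylsilyloxy)propan-2-yl]cyclohexyl}propanoic acid F3. Its alkoxide lactonises in the flask to the spirolactone, 3-{(5S,6R,7S,10R)-6,10-dimethyl-2-oxo-7-[2-(triethylsilyloxy)propan-2-yl]-1-oxaspiro[4.5]decan-6-yl}propanoic acid F4. The dianion of commercial methyl 3-oxopentanoate (NaH, then n-BuLi, THF, 0 °C) is then acylated at its γ-carbon by the lactone to give 23, which cyclodehydrates (PPTS) and returns to the route at 24.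

Step 11. The condensation may stall, because the ketone is a poor Knoevenagel acceptor and the β-keto ester CH2 is only weakly acidic, and premature ionisation of the acetal may compete. The fallback sets out from 24 and replaces condensation by conjugate addition. Addition of the β-keto ester to (E)-1-nitroprop-1-ene (Et3N cat., CH2Cl2) gives the nitro adduct, 3-{(2E,5S,6R,7S,10R)-2-[4-(methoxycarbonyl)-5-methyl-6-nitro-3-oxohexan-2-ylidene]-6,10-dimethyl-7-[2-(triethylsilyloxy)propan-2-yl]-1-oxaspiro[4.5]decan-6-yl}propanoic acid F5. A Nef reaction (NaOMe, MeOH; then cold aq. H2SO4) gives the aldehyde, 3-{(2E,5S,6R,7S,10R)-2-[4-(methoxycarbonyl)-5-methyl-3,6-dioxohexan-2-ylidene]-6,10-dimethyl-7-[2-(triethylsilyloxy)propan-2-yl]-1-oxaspiro[4.5]decan-6-yl}propanoic acid F6. Under the conditions of step 12 this closes and loses its silyl group to give the dihydrotropone, 3-[(2S,2'R,3'S,6'R)-3'-(2-hydroxypropan-2-yl)-6-(methoxycarbonyl)-2',5,6',8-tetramethyl-7-oxo-3,5,6,7-tetrahydrospiro[cyclohepta[b]furan-2,1'-cyclohexan]-2'-yl]propanoic acid F7. Dehydrogenation with DDQ (PhH, 60 °C) returns to the route at 28.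

**Further compounds**

F1 | step 3 | (3R,2E)-2-(but-3-en-2-ylidene)-3-methyl-3-(2-methylprop-1-en-1-yl)cyclopentan-1-one | CC(C)=C[C@@]1(C)CCC(=O)/C1=C(C)/C=C
F2 | step 3 | (3aR,4R)-3a,7-dimethyl-4-(prop-1-en-2-yl)-2,3,3a,4,5,6-hexahydro-1H-inden-1-one | CC1=C2C(=O)CC[C@]2(C)[C@@H](C(C)=C)CC1
F3 | step 10 | 3-{(1R,2S,3R,6S)-2-(3-ethoxy-3-oxopropyl)-2-hydroxy-1,3-dimethyl-6-[2-(triethylsilyloxy)propan-2-yl]cyclohexyl}propanoic acid | CCOC(=O)CC[C@]1(O)[C@H](C)CC[C@H](C(C)(C)O[Si](CC)(CC)CC)[C@@]1(C)CCC(=O)O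
F4 | step 10 | 3-{(5S,6R,7S,10R)-6,10-dimethyl-2-oxo-7-[2-(triethylsilyloxy)propan-2-yl]-1-oxaspiro[4.5]decan-6-yl}propanoic acid | O=C1CC[C@]2(O1)[C@H](C)CC[C@H](C(C)(C)O[Si](CC)(CC)CC)[C@@]2(C)CCC(=O)O
F5 | step 11 | 3-{(2E,5S,6R,7S,10R)-2-[4-(methoxycarbonyl)-5-methyl-6-nitro-3-oxohexan-2-ylidene]-6,10-dimethyl-7-[2-(triethylsilyloxy)propan-2-yl]-1-oxaspiro[4.5]decan-6-yl}propanoic acid | COC(=O)C(C(C)C[N+](=O)[O-])C(=O)/C(C)=C1\CC[C@]2(O1)[C@H](C)CC[C@H](C(C)(C)O[Si](CC)(CC)CC)[C@@]2(C)CCC(=O)O
F6 | step 11 | 3-{(2E,5S,6R,7S,10R)-2-[4-(methoxycarbonyl)-5-methyl-3,6-dioxohexan-2-ylidene]-6,10-dimethyl-7-[2-(triethylsilyloxy)propan-2-yl]-1-oxaspiro[4.5]decan-6-yl}propanoic acid | COC(=O)C(C(C)C=O)C(=O)/C(C)=C1\CC[C@]2(O1)[C@H](C)CC[C@H](C(C)(C)O[Si](CC)(CC)CC)[C@@]2(C)CCC(=O)O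
F7 | step 11 | 3-[(2S,2'R,3'S,6'R)-3'-(2-hydroxypropan-2-yl)-6-(methoxycarbonyl)-2',5,6',8-tetramethyl-7-oxo-3,5,6,7-tetrahydrospiro[cyclohepta[b]furan-2,1'-cyclohexan]-2'-yl]propanoic acid | COC(=O)C1C(C)C=C2C[C@]3(OC2=C(C)C1=O)[C@H](C)CC[C@H](C(C)(C)O)[C@@]3(C)CCC(=O)O
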